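(The numbers are assumed; no experiment stands behind them.)

Four flasks wait on the bench.

| flask | substrate | first nucleophile | second nucleophile | temperature | time | remark |
|---|---|---|---|---|---|---|
| south-west | 5.0 mM | 9.00 mM | 7.50 mM (fed, over 4.0 min) | 80 °C | 10 min | all else is in the flask from the start; the feed brings no volume worth counting |
| south | 5.0 mM | 9.00 mM | 7.50 mM (in portions, 3, over 4.0 min) | 80 °C | 10 min | first portion at the start, last at 4.0 min |
| south-east | 5.0 mM | 9.00 mM | 7.50 mM | 80 °C | 10 min | everything together at the start |
| east | 5.0 mM | 9.00 mM | 7.50 mM (fed, over 4.0 min) |  | 10 min | the addition at 40 °C, then warmed to 80 °C; the feed brings no volume worth counting |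

    first nucleophile + intermediate → target (k1 = 46.3 M⁻¹ s⁻¹, Ea1 = 56.0 kJ mol⁻¹)
    first nucleophile ⇌ dormant form (K2 = 3.1, k2 = 0.00687 s⁻¹, Ea2 = 108 kJ mol⁻¹, ΔH2 = −43.0 kJ mol⁻¹)
    target ⇌ isomer of the product (K3 = 0.552, k3 = 0.0295 s⁻¹, Ea3 = 105 kJ mol⁻¹, ΔH3 = 6.00 kJ mol⁻¹)
    substrate → intermediate (k4 = 0.0196 s⁻¹, Ea4 = 104 kJ mol⁻¹)
    second nucleophile + intermediate → other capture product (k5 = 56.6 M⁻¹ s⁻¹, Ea5 = 57.0 kJ mol⁻¹)
    intermediate → solvolysis product (k6 = 0.0475 s⁻¹, Ea6 = 89.0 kJ mol⁻¹)
    (constants at 80 °C)

- all constants are for 80 °C and move with temperature by the activation energies and enthalpies

1. the flask that comes out highest in amount of target, in percent of the substrate charged, or "all alike" when all lie within 1.5 percentage points (south-west / south / south-east / east / all alike)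
2. target at the end, in percent of the substrate charged, south-west
3. target at the end, in percent of the substrate charged, south
4. target at the end, in percent of the substrate charged, south-east
5. target at the end, in percent of the substrate charged, east

To whoever takes over:

1. At 80 °C the substrate turns into the intermediate, with a mean life of 51.0 s. In south-east the intermediate has a half-life of 1.7 s by first nucleophile alone, shorter than the substrate's 0.59 min, so it leaves as fast as it forms (a steady state). What matters is where it goes.

2. I freeze the flask at that mean life. Let B be free first nucleophile and D free second nucleophile. Ignoring what capture uses, first nucleophile relaxing towards its dormant form keeps a fraction g = 72.0% free, so B = 6.48 mM.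

3. In south-west the feed has delivered D = 1.59 mM by then. The rate to target, divided by the sum of the rates out of the intermediate, is 68.5%. This capture share, a selectivity, is what I carry.

4. In south, D is one portion, so the share is 61.3%. In south-east, D is the whole charge, so the share is 38.8%. I take east as south-east, assuming the substrate waits out the cold addition.

5. Target and isomer of the product relax with a half-life of 0.139 min in south-west, shorter than the 10 min run, so target ends as 64.4% of that pair.

6. When you come, I expect target at 44.1% in south-west, 39.5% in south, and 25.0% in south-east and east. South-west comes highest in my reckoning.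

7. Do not hurry the second nucleophile: my share falls from 68.5% towards 38.8% as D rises.

The forecast picks south-west, with 42.5%, 38%, 25.7% and 26.7% for south-west, south, south-east and east. Its ground is “holding back the second nucleophile therefore favours the target most with a steady feed”. It stands below me in south-west and south, and above me in south-east and east.

The flasks give 42.0% in south-west, 38.0% in south, 25.7% in south-east and 26.1% in east, so south-west is highest. In south-west the substrate half-life of 0.59 min is shorter than the 4.0 min feed, and at 2.00 min, with half the feed in, 96% of the turnover to target up to the end is behind it. Target plus isomer of the product ends at 65.1% there, beside my capture share of 68.5%. For a neighbour of south-west charged with 15 mM of first nucleophile, my share becomes 78.4%, which gives 50.5% target. That neighbour of south-west ends at 48.9%.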